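## Structural features

The target is a 1H-indole, a benzene ring (ring A: C3a, C4, C5, C6, C7, C7a) fused along the C3a–C7a bond to a pyrrole ring (ring B: N1, C2, C3, C3a, C7a); it is planar and has no stereocentre and no side chain. Four carbons carry bromine, C2 and C3 in ring B and C4 and C7 in ring A, so only N1–H, C5–H and C6–H are left. C4 and C7 are para to each other and are the ring A positions that electrophilic substitution of an indole reaches last (C3, then C2, then C5 and C6), so these two bromines must be in place before ring B exists. The bromines on C3 and C4 are peri neighbours and the one on C7 flanks N1–H, which makes ring B crowded on both sides and electron-poor. N-unsubstituted 2,3-dibromoindoles are fragile toward acid, light and oxidants, and the aryl C–Br bonds are at risk from alkyllithiums, zerovalent metals and tin radicals, which excludes most metal-catalysed indole syntheses. The real difficulty is therefore regiochemical and chemoselective: four bromines on defined carbons, and a closure of ring B that tolerates all of them and spares the product further contact with electrophilic bromine. The feature that the key step exploits is the chain N1–C2(Br)=C3(Br)–C3a: C2 is bonded only to N1, C3 and bromine, C3 only to C2, C3a and bromine, and if the C2 bromine is moved to C3, the C2–C3 bond can be opened to an isocyanide carbon on N1 and a dibromomethyl carbon on C3a. The target (C8H3Br4N) is thus a constitutional isomer of a 1,4-dibromobenzene that bears these two groups on its adjacent free positions, and C2–C3 is the only bond that is missing.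

## Logic of the disconnections

In one sentence: 12 is made by base-induced 5-endo-dig closure of the C2–C3 bond in its open isomer 7, with a shift of one bromine from C3 to C2.

12 to 7. The C2–C3 bond of ring B is cut, and in the same operation the bromine on C2 is returned to C3.
- Reason: C2 and C3 are the only skeletal atoms outside ring A. A cut between them leaves each one hanging on ring A by a bond that is easy to make (N1–C7a, C3–C3a).
- Gain: a fragile bicyclic heteroarene becomes a tetrasubstituted benzene of the same formula. The position of every bromine is fixed by construction, and no indole is ever brominated.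
- Demand on the forward step: a carbanion must be made at the benzylic carbon beside two aryl C–Br bonds and an isocyanide. It must close faster than the carbenoid decays, and one bromine must travel from C3 to C2.

7 to 6. The isocyanide carbon is traced back to an N-formyl carbon; no skeletal bond is cut.
- Reason: the isocyanide is too reactive to be carried through halogenation chemistry.
- Gain: a bench-stable amide.
- Demand: a dehydration that does not trigger loss of hydrogen bromide across N–H and the benzylic C–Br.

6 to 5. The two benzylic C–Br bonds are cut and replaced by C=O.
- Reason: the aldehyde is the natural oxidation level of this carbon, and it also activates the ring for the C–N bond formation that comes earlier.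
- Gain: two bromines fewer and a robust functional group.
- Demand: a deoxygenative dibromination on a hindered, electron-poor aldehyde that stands next to a formamide.

5 to 4. The N–C(formyl) bond, the future N1–C2 bond, is cut.
- Reason: it is an ordinary acylation.
- Gain: the one-carbon unit C2 is removed.
- Demand: a formyl donor strong enough for a weakly nucleophilic aniline.

4 to 3. The C7a–N1 bond is cut and replaced by C–F.
- Reason: the ortho formyl group makes this carbon electrophilic, and fluoride is displaced far more readily than the bromide at the other ortho position.
- Gain: nitrogen enters without any metal.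
- Demand: selectivity for C–F over C–Br, and reversibility of any attack on the carbonyl group.

3 to 1 (through 2). The C3a–C3 bond is cut.
- Reason: the ring proton between fluorine and bromine in 1 is the most acidic one, so deprotonation marks exactly the carbon that must become C3a.
- Gain: a commercial trihalobenzene that already holds the para-dibromo pattern of C4 and C7.
- Demand: a temperature low enough that 2 neither eliminates to an aryne nor starts a halogen dance.

## Other disconnections considered

Alternative 1: the first that comes to mind.
- Cut: the C2–Br and C3–Br bonds, then ring B by a nitroarene–vinyl Grignard annulation.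
- Forward: Bartoli indole synthesis of 1,4-dibromo-2-nitrobenzene A1 gives 4,7-dibromo-1H-indole A2. The key step is then a double electrophilic bromination through 3,4,7-tribromo-1H-indole A3.
- Ground: this plan is shorter on paper, but its finishing step forms no skeletal bond and rests only on the innate reactivity order of the indole.
  - The second bromination must go by ipso attack at C3, beside the peri C4 bromine, followed by migration to C2 on an already electron-poor ring.
  - That pathway competes with attack at C5 and C6 and with oxidation at C2.
  - The acid-, light- and oxidant-sensitive N–H product is in contact with positive bromine throughout.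
  - The annulation needs three equivalents of the Grignard reagent beside two aryl C–Br bonds.
  - The chosen plan places each bromine by construction and forms the sensitive ring last, as its anion.

Alternative 2:
- Cut: C3a–C4 and C7–C7a, so that ring A is made from another ring.
- Forward: an inverse-demand Diels–Alder reaction of 2,5-dibromothiophene 1,1-dioxide A4 with the free C4=C5 bond of tert-butyl 2,3-dibromopyrrole-1-carboxylate A5. A4 is a symmetrical diene with both ring A bromines at its termini. Cheletropic extrusion of the sulfonyl bridge leads to the cis-3a,7a-dihydroindole A6, dehydrogenation to the N-Boc indole A7, and carbamate cleavage to the target.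
- Ground: the symmetry of A4 removes any regiochemical question, but the dienophile is an aromatic bond whose donor strength is lowered by two bromines and a carbamate, so the cycloaddition should be slow against self-dimerisation of A4.
  - A6 has three ways to become aromatic: dehydrogenation, dehydrobromination after a hydrogen shift, and C7a–N1 cleavage. Only the first keeps all atoms.
  - A5 runs against the α,α′ preference of pyrrole bromination, so the plan is longer than it looks.

Alternative 3:
- Cut: N1–C7a and C3–C3a at once.
- Forward: fluoride-induced generation of the symmetrical aryne 3,6-dibromobenzyne A9 from 3,6-dibromo-2-(trimethylsilyl)phenyl trifluoromethanesulfonate A8. A formal [3+2] annulation follows with methyl 2-[(tert-butoxycarbonyl)amino]acrylate A10: nitrogen adds to the aryne and the aryl anion closes on the acrylate, giving the indoline A11.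
- Ground: the two equal bromines beside the triple bond make both modes of addition identical, which is attractive.
  - A11 is at the wrong oxidation level, however. Ester removal, dehydrogenation, carbamate cleavage and both ring B brominations remain, so the whole C2/C3 problem is postponed to the electrophilic chemistry of Alternative 1.
  - A8 itself needs several steps, so step economy is clearly worse.

Key step: step 6

Assumption: LiN(iPr)2 is taken from a bought solution, so its preparation is not part of steps 1 and 6.

## Steps

Step 1
Reactants: 1 1,4-dibromo-2-fluorobenzene
Product: 3 3,6-dibromo-2-fluorobenzaldehyde, via aryllithium 2 (not isolated)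
Conditions: LiN(iPr)2 (1.05 equiv), THF, −78 °C; DMF, −78 °C; aq. HCl
Reagents that add atoms: N,N-dimethylformamide, CN(C)C=O
Why: Directed ortho-lithiation followed by formylation with DMF: the C3–H of 1 lies between F and Br and is by far the most acidic ring proton, so the base should take it alone. At −78 °C aryllithium 2 should neither lose LiF or LiBr to an aryne nor start a halogen dance before DMF traps it. This one C–C bond fixes the 1,2,3,4-substitution pattern of ring A.

Step 2
Reactants: 3 3,6-dibromo-2-fluorobenzaldehyde
Product: 4 2-amino-3,6-dibromobenzaldehyde
Conditions: aq. NH3 (excess), DMSO, 80 °C, sealed tube; aqueous work-up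
Reagents that add atoms: ammonia, N
Why: Nucleophilic aromatic substitution by addition–elimination: the formyl group (or its aldimine, formed reversibly) activates both ortho positions, but fluoride is displaced far faster than bromide because the addition is rate-limiting, so only the C–F carbon should react. Aqueous work-up hydrolyses any aldimine, and the two ortho substituents plus the N–H···O=C hydrogen bond should keep 4 from self-condensation.

Step 3
Reactants: 4 2-amino-3,6-dibromobenzaldehyde
Product: 5 N-(3,6-dibromo-2-formylphenyl)formamide
Conditions: HCO2H, Ac2O (premixed, 55 °C), then 4, THF, 0 → 40 °C
Reagents that add atoms: formic acid, OC=O (delivered as acetic formic anhydride, CC(=O)OC=O)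
Why: N-Formylation with a mixed anhydride: acetic formic anhydride transfers only its more electrophilic formyl group and is reactive enough for a hindered, electron-poor aniline. The aldehyde should stay untouched in the absence of strong acid.

Step 4
Reactants: 5 N-(3,6-dibromo-2-formylphenyl)formamide
Product: 6 N-[3,6-dibromo-2-(dibromomethyl)phenyl]formamide
Conditions: BBr3 (3 equiv), CH2Cl2, 0 °C → rt; ice-water
Reagents that add atoms: boron tribromide, BrB(Br)Br
Why: Deoxygenative gem-dibromination of an aromatic aldehyde with BBr3, a known reaction type driven by B–O bond formation, in which bromide is delivered twice to the boron-activated carbonyl carbon. The excess reagent ties up the formamide oxygen as its boron complex, which should suppress participation at the benzylic carbon and is released on quench; the aryl C–Br bonds are inert.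

Step 5
Reactants: 6 N-[3,6-dibromo-2-(dibromomethyl)phenyl]formamide
Product: 7 1,4-dibromo-2-(dibromomethyl)-3-isocyanobenzene
Conditions: POCl3 (1.2 equiv), CH2Cl2, −30 °C, then Et3N (3 equiv) slowly, → 0 °C; cold aq. Na2CO3
Reagents that add atoms: none
Why: Dehydration of a formamide to an isocyanide by O-phosphorylation and base-induced α-elimination, the standard POCl3/amine method. Adding POCl3 before the base means that the amine meets the O-activated imidate and not a free N–H next to a benzylic bromide. The doubly ortho-flanked CHBr2 group should resist substitution at or below 0 °C, and 2,6-disubstituted aryl isocyanides are the most robust of their class.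

Step 6
Reactants: 7 1,4-dibromo-2-(dibromomethyl)-3-isocyanobenzene
Product: 12 2,3,4,7-tetrabromo-1H-indole, via dibromobenzyllithium carbenoid 8 (not isolated), via 2-lithio-3H-indole 9 (not isolated), via pentabromo-3H-indole 10 (not isolated), via lithium indolide 11 (not isolated)
Conditions: LiN(iPr)2 (1.1 equiv), LiBr (5 equiv), THF (0.01 M), −78 °C, slow addition of 7, then → −20 °C; AcOH, −78 °C; exclusion of light
Reagents that add atoms: none
Why: Proposed new method: LiN(iPr)2 removes the only acidic proton of 7, the benzal C–H, and gives carbenoid 8, in which the flanking aryl C–Br and N≡C groups force both benzylic bromines out of the ring plane, so that the carbanion lobe lies in the plane and points at the isocyanide carbon. Attack on that carbon forms C2–C3 and closes ring B in the 5-endo-dig mode to imidoyllithium 9; this is the closure of the Ito–Saegusa indole synthesis (o-lithiomethylphenyl isocyanide to indole), the closest known reaction type, here extended to an α,α-dibromo carbanion. The parent 2-lithio-3H-indole becomes aromatic by a proton shift from C3, whereas 9 has only bromine there and should become aromatic by a bromine shift, because a C3–Br bond of a 3,3-dibromo-3H-indole is a positive-bromine donor (its loss leaves an aromatic indolide) and the sp2 carbanion at C2 is the strongest bromophile present. The shift is expected to run as a relay of the halogen-dance type: 9 takes bromine from a C(sp3)Br2 unit of a second molecule to give pentabromide 10, 10 passes its C3 bromine to the next 9 and thereby becomes indolide 11 while a new 10 is formed, and the sink is 11, the most stabilised anion available. β-Elimination of LiBr from 9 is no escape, since it would put a cumulated N=C=C unit into a five-membered ring. The selectivity needed is closure against α-elimination of LiBr from 8; that loss is reversible in the presence of bromide while its follow-up reactions are bimolecular, hence the added LiBr, the low temperature and the high dilution. Chemoselectivity toward C4–Br and C7–Br comes from the reagent class, as a lithium amide deprotonates but does not exchange aryl bromides, and no low-valent metal or radical chain is present. No stereocentre is formed, and acetic acid turns 11 into 12, so the whole step is an isomerisation of 7.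

## Compound list

1 | 1,4-dibromo-2-fluorobenzene | Fc1cc(Br)ccc1Br | starting material
2 | (3,6-dibromo-2-fluorophenyl)lithium | [Li]c1c(F)c(Br)ccc1Br | intermediate
3 | 3,6-dibromo-2-fluorobenzaldehyde | O=Cc1c(F)c(Br)ccc1Br | intermediate
4 | 2-amino-3,6-dibromobenzaldehyde | Nc1c(Br)ccc(Br)c1C=O | intermediate
5 | N-(3,6-dibromo-2-formylphenyl)formamide | O=CNc1c(Br)ccc(Br)c1C=O | intermediate
6 | N-[3,6-dibromo-2-(dibromomethyl)phenyl]formamide | O=CNc1c(Br)ccc(Br)c1C(Br)Br | intermediate
7 | 1,4-dibromo-2-(dibromomethyl)-3-isocyanobenzene | [C-]#[N+]c1c(Br)ccc(Br)c1C(Br)Br | intermediate
8 | [dibromo(3,6-dibromo-2-isocyanophenyl)methyl]lithium | [Li]C(Br)(Br)c1c(Br)ccc(Br)c1[N+]#[C-] | intermediate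
9 | (3,3,4,7-tetrabromo-3H-indol-2-yl)lithium | [Li]C1=Nc2c(Br)ccc(Br)c2C1(Br)Br | intermediate
10 | 2,3,3,4,7-pentabromo-3H-indole | BrC1=Nc2c(Br)ccc(Br)c2C1(Br)Br | intermediate
11 | lithium 2,3,4,7-tetrabromoindol-1-ide | [Li+].Brc1[n-]c2c(Br)ccc(Br)c2c1Br | intermediate
12 | 2,3,4,7-tetrabromo-1H-indole | Brc1[nH]c2c(Br)ccc(Br)c2c1Br | target

## Step count and least certain steps

Total step count: 6. Longest linear sequence: 6 (the route is fully linear).

**Step 6 (key step, bears the label).**
- The closure turns a halogen-stabilised carbanion into a non-stabilised sp2 carbanion, so it should be slower and less favourable than in the parent reaction. α-Elimination of LiBr from the carbenoid may then win, followed by bimolecular capture of the carbene by isocyanide groups.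
- The second weak point is capture of a proton instead of bromine at C2, which would spread the bromine inventory unevenly over the indole molecules.
- The third is attack of one carbanion on the isocyanide of another molecule.
- Fallback in known chemistry, from 4 back to 12. Ramirez olefination of 4 (CBr4, PPh3, CH2Cl2, 0 °C) should give 3,6-dibromo-2-(2,2-dibromovinyl)aniline F1. Cs2CO3 in DMSO should then effect dehydrobromination and 5-endo-dig closure of N1–C2 to 2,4,7-tribromo-1H-indole F2, the metal-free way to 2-bromoindoles. NBS (1 equiv, THF, −78 °C, dark) should brominate the free C3 position and give 12. This gives up the C2–C3 closure for a closure at nitrogen and accepts one electrophilic bromination.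

**Step 4.**
- The second C–O to C–Br exchange must pass a cation-like state at a benzylic carbon on an electron-poor, doubly ortho-substituted ring. It may stall, so that hydrolysis on work-up returns the aldehyde.
- Where ionisation does occur, participation of the formamide oxygen (six-membered ring closure onto the benzylic carbon) competes with bromide.
- Fallback from 5 back to 7, in which nitrogen is first turned into a group that cannot participate. Dehydration of 5 (POCl3, Et3N, CH2Cl2, 0 °C) should give 3,6-dibromo-2-isocyanobenzaldehyde F3. Addition of Br2 (1 equiv, CH2Cl2, −78 °C) should give N-(3,6-dibromo-2-formylphenyl)carbonimidic dibromide F4. PBr5 (ClCH2CH2Cl, 60 °C), which this masked substrate should tolerate, should give N-[3,6-dibromo-2-(dibromomethyl)phenyl]carbonimidic dibromide F5. PPh3 (1 equiv, CH2Cl2, 0 °C) should strip the two imidoyl bromines, the softest positive bromine in F5, and return 7.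

**Step 5.**
- The amine may meet the N–H before the oxygen is fully activated. Loss of hydrogen bromide across N–H and the benzylic C–Br (1,4-elimination) and oligomerisation would follow.
- Slow chloride-for-bromide exchange at the benzylic carbon is a lesser concern.
- Fallback from 5 back to 7, in which both oxygens are activated in one flask before any base is present. (PhO)3P and Br2 (2.5 equiv each, CH2Cl2, −60 °C → rt) should convert the formamide and the aldehyde together and give N-[3,6-dibromo-2-(dibromomethyl)phenyl]methanimidoyl bromide F6. Et3N, added last, should remove hydrogen bromide and give 7. The free N–H formamide next to CHBr2 never meets a base.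

**Step 2.**
- At the temperature that the substitution needs, condensation of ammonia with the aldehyde may run on to aminal-type oligomers.
- Some attack at the other ortho carbon (C–Br) cannot be excluded.
- Fallback from 3 back to 4. NaN3 (DMSO, rt to 40 °C), a better and non-condensing nucleophile, should give 2-azido-3,6-dibromobenzaldehyde F7. Staudinger reduction (PPh3, THF/H2O, rt) should then give 4.

## Further compounds

F1 | step 6 | 3,6-dibromo-2-(2,2-dibromovinyl)aniline | Nc1c(Br)ccc(Br)c1C=C(Br)Br
F2 | step 6 | 2,4,7-tribromo-1H-indole | Brc1cc2c(Br)ccc(Br)c2[nH]1
F3 | step 4 | 3,6-dibromo-2-isocyanobenzaldehyde | [C-]#[N+]c1c(Br)ccc(Br)c1C=O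
F4 | step 4 | N-(3,6-dibromo-2-formylphenyl)carbonimidic dibromide | BrC(Br)=Nc1c(Br)ccc(Br)c1C=O
F5 | step 4 | N-[3,6-dibromo-2-(dibromomethyl)phenyl]carbonimidic dibromide | BrC(Br)=Nc1c(Br)ccc(Br)c1C(Br)Br
F6 | step 5 | N-[3,6-dibromo-2-(dibromomethyl)phenyl]methanimidoyl bromide | BrC=Nc1c(Br)ccc(Br)c1C(Br)Br
F7 | step 2 | 2-azido-3,6-dibromobenzaldehyde | [N-]=[N+]=Nc1c(Br)ccc(Br)c1C=O
A1 | alternative 1 | 1,4-dibromo-2-nitrobenzene | O=[N+]([O-])c1cc(Br)ccc1Br
A2 | alternative 1 | 4,7-dibromo-1H-indole | Brc1ccc(Br)c2[nH]ccc12
A3 | alternative 1 | 3,4,7-tribromo-1H-indole | Brc1c[nH]c2c(Br)ccc(Br)c12
A4 | alternative 2 | 2,5-dibromothiophene 1,1-dioxide | O=S1(=O)C(Br)=CC=C1Br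
A5 | alternative 2 | tert-butyl 2,3-dibromo-1H-pyrrole-1-carboxylate | CC(C)(C)OC(=O)n1ccc(Br)c1Br
A6 | alternative 2 | tert-butyl cis-2,3,4,7-tetrabromo-3a,7a-dihydro-1H-indole-1-carboxylate (racemic, one enantiomer drawn) | CC(C)(C)OC(=O)N1C(Br)=C(Br)[C@H]2C(Br)=CC=C(Br)[C@@H]12
A7 | alternative 2 | tert-butyl 2,3,4,7-tetrabromo-1H-indole-1-carboxylate | CC(C)(C)OC(=O)n1c(Br)c(Br)c2c(Br)ccc(Br)c12
A8 | alternative 3 | 3,6-dibromo-2-(trimethylsilyl)phenyl trifluoromethanesulfonate | C[Si](C)(C)c1c(Br)ccc(Br)c1OS(=O)(=O)C(F)(F)F
A9 | alternative 3 | 3,6-dibromobenzyne (1,4-dibromocyclohexa-1,3-dien-5-yne) | BrC1=CC=C(Br)C#C1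
A10 | alternative 3 | methyl 2-[(tert-butoxycarbonyl)amino]acrylate | C=C(NC(=O)OC(C)(C)C)C(=O)OC
A11 | alternative 3 | 1-tert-butyl 2-methyl 4,7-dibromo-2,3-dihydro-1H-indole-1,2-dicarboxylate (racemic) | COC(=O)C1Cc2c(Br)ccc(Br)c2N1C(=O)OC(C)(C)C
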